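A closed, stirred vessel holds free monomer and initiator, and living ends add monomer until they die.

| setting | alpha | zeta |
|---|---|---|
| free monomer | 0.050 M | 0.015 M |
| initiator | 1.2 mM | 1.2 mM |
| time | 3.0 min | 3.0 min |

    free monomer + initiator → living end + monomer in chains (k1 = 1.24 L mol⁻¹ s⁻¹)
    free monomer + living end → monomer in chains + living end, rate k2*[living end]*[free monomer] (k2 = 5.27 L mol⁻¹ s⁻¹)
    living end → dead end (k3 = 0.00269 s⁻¹)

- the average divides the monomer in chains by the number of chains begun, living and dead together
- run time (alpha): 3.0 min

1. which of the two ends with the longer chains by the average number of monomer units in a chain (chains begun, living or dead) ("neither" if they lie within 10%) (alpha / zeta / neither)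
2. average number of monomer units in a chain (chains begun, living or dead) at the end, alpha
3. average number of monomer units in a chain (chains begun, living or dead) at the end, zeta

Dispose of initiation first. Its time, the inverse of k1[free monomer], is 16.1 s in alpha and 53.8 s in zeta, shorter than the run. So estimate the chains begun as the initiator charge, 1.2 mM, from the start.

Two times remain. Take 2.64 min as the monomer time, the time in which living ends at the full initiator charge cut free monomer by a factor e. This loss is pseudo-first-order. Living ends die, though, so the run of 3.0 min counts as a shorter exposure, the time integral of their surviving fraction: 2.38 min. Neither time contains the free monomer charge, so this reckoning gives both flasks one share: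

share reacted = 1 − exp(−exposure / monomer time) = 59.4%

length, alpha = share × [free monomer] / [initiator] = 24.8

length, zeta = 7.43

Longer chains: alpha.

The forecast says alpha, with 24 for alpha and 7.05 for zeta, and warns: “Monomer depletion matters, so constant-monomer shortcuts fail”.

The simulation gives alpha, with 24.0 for alpha and 7.04 for zeta.

My share leaves 40.6% of the free monomer. At the end alpha keeps 42% and zeta 49%, so the reckoning runs high for zeta. Now read zeta at 8.0 min. The monomer time stays 2.64 min, and the exposure grows to 4.49 min. The length for zeta at that reading comes to 10.2. The simulation reads 10.3 for that flask, with 19% of the charged free monomer still there.

(The numbers belong to no real substance; the result is computed.)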